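**Retrosynthetic overview**
- The target is the O-debenzylation product of a mono-benzyl ether. Its oxolane (the only ring) is closed in the penultimate step by forming the C7–O bond: the C9' hydroxyl adds to a p-quinone methide generated at the benzylic carbon of the free-phenol ring.
- The cyclisation substrate is an open-chain tetraol phenol, obtained by exhaustive LiAlH4 reduction of a 2-aryl-4-(aryl-hydroxymethyl)-5-oxooxolane-3-carboxylic acid.
- That lactone acid comes from an aldol of a cis-paraconic acid dianion with vanillin acetate (C7–C8 bond; attack trans to the carboxylate fixes C8).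
- The cis-paraconic acid comes from Pinnick oxidation and lactonisation of the D-proline anti-aldol of O-benzylvanillin with methyl 4-oxobutanoate (sets C7' and C8').
- Ring order: temporary γ-lactone template (step 2), opened (step 4), then the oxolane (step 5).

Assumption: lignan locants are used (C7–C8–C9 becomes oxolane C2–C3–CH2OH; C7'–C8'–C9' becomes the carbinol carbon, oxolane C4 and the ring OCH2); the building blocks and D-proline are bought; a carbinol carbon carried as an epimer mixture is written without a stereo mark in its SMILES.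

**Step 1**
Reactants: 1 4-(benzyloxy)-3-methoxybenzaldehyde; 2 methyl 4-oxobutanoate
Product: 3 methyl (3R,4S)-4-[4-(benzyloxy)-3-methoxyphenyl]-3-formyl-4-hydroxybutanoate
Conditions: D-proline (20 mol%), DMF, 4 °C, 48 h (2 equiv of 2); crude product used at once
Reagents that add atoms: none
Why: Enamine (List–Houk) cross-aldol in which the E-enamine of 2 formed with D-proline adds to the Si face of the non-enolisable aldehyde 1 through the acid-bridged chair transition state, giving the anti aldol and setting C7' (S) and C8' together.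

**Step 2**
Reactants: 3 methyl (3R,4S)-4-[4-(benzyloxy)-3-methoxyphenyl]-3-formyl-4-hydroxybutanoate
Product: 5 (2S,3R)-2-[4-(benzyloxy)-3-methoxyphenyl]-5-oxooxolane-3-carboxylic acid, via hydroxy acid 4 (not isolated)
Conditions: NaClO2, NaH2PO4, 2-methyl-2-butene, t-BuOH/H2O, 0 °C; then pyridinium p-toluenesulfonate (10 mol%), PhMe, 50 °C
Reagents that add atoms: sodium chlorite [Na+].[O-]Cl=O
Why: Pinnick oxidation converts the epimerisable α-branched aldehyde to the acid without touching C8', and mild acid-catalysed lactonisation of the benzylic hydroxyl onto the methyl ester (the only five-membered option) gives the cis γ-lactone with both centres retained.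

**Step 3**
Reactants: 5 (2S,3R)-2-[4-(benzyloxy)-3-methoxyphenyl]-5-oxooxolane-3-carboxylic acid; 6 4-formyl-2-methoxyphenyl acetate
Product: 8 (2S,3R,4S)-4-[(4-acetoxy-3-methoxyphenyl)(hydroxy)methyl]-2-[4-(benzyloxy)-3-methoxyphenyl]-5-oxooxolane-3-carboxylic acid (both carbinol epimers), via dilithium dianion 7 (not isolated)
Conditions: LiN(SiMe3)2 (2.3 equiv), THF, −78 °C, 1 h; 6, −78 °C, 30 min; AcOH, −78 °C
Reagents that add atoms: none
Why: Aldol addition of the carboxylate/lactone-enolate dianion, which is attacked on the face opposite the cis aryl and carboxylate groups so that the new substituent at C8 is trans to the carboxylate (C8 set); the carboxylate blocks deprotonation at C8', and the C7 epimer ratio is irrelevant because C7 is re-set in step 5.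

**Step 4**
Reactants: 8 (2S,3R,4S)-4-[(4-acetoxy-3-methoxyphenyl)(hydroxy)methyl]-2-[4-(benzyloxy)-3-methoxyphenyl]-5-oxooxolane-3-carboxylic acid
Product: 9 (1S,2S,3R,4RS)-1-[4-(benzyloxy)-3-methoxyphenyl]-4-(4-hydroxy-3-methoxyphenyl)-2,3-bis(hydroxymethyl)butane-1,4-diol
Conditions: LiAlH4 (6 equiv), THF, 0 °C → rt; aq. KNaC4H4O6 work-up at pH 7
Reagents that add atoms: none
Why: Exhaustive hydride reduction opens the lactone to the C9 and C7' alcohols, reduces the acid to the C9' alcohol and cleaves the aryl acetate, so only the C7 aryl ring carries a free phenol; this is what distinguishes the two benzylic carbinols (with identical rings one C7 epimer would be meso), and no stereocentre is touched.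

**Step 5**
Reactants: 9 (1S,2S,3R,4RS)-1-[4-(benzyloxy)-3-methoxyphenyl]-4-(4-hydroxy-3-methoxyphenyl)-2,3-bis(hydroxymethyl)butane-1,4-diol
Product: 11 [(2S,3R,4S)-4-[(S)-[4-(benzyloxy)-3-methoxyphenyl](hydroxy)methyl]-2-(4-hydroxy-3-methoxyphenyl)oxolan-3-yl]methanol, via quinone methide 10 (not isolated)
Conditions: (PhO)2P(O)OH (10 mol%), 5 Å molecular sieves, CH2Cl2/MeCN 4:1, 0.01 M, 25 °C
Reagents that add atoms: none
Why: Proposed new method: phenol-gated, stereoconvergent dehydrative 5-exo cycloetherification, in which the phosphoric acid hydrogen-bonds the phenol and the benzylic hydroxyl of the 4-hydroxy-3-methoxyphenyl carbinol and expels water to give the phosphate-bound p-quinone methide 10 from both C7 epimers, while the O-benzylated carbinol at C7' cannot form a neutral quinone methide and is not ionised by this weak acid; the primary C9' hydroxyl then adds to the exocyclic carbon anti to the C8 hydroxymethyl group, setting C7 (S) and closing the oxolane, and the same 2,3-trans-3,4-trans isomer is also the thermodynamic sink because the p-hydroxybenzyl ether re-ionises under the catalyst; the closest known reaction types are phosphoric-acid-catalysed 1,6-additions to p-quinone methides made in situ from p-hydroxybenzyl alcohols and strong-acid benzylic cyclisations of protected lignan polyols, and what has not been shown is hydroxyl capture on an unprotected tetraol with discrimination between two benzylic carbinols and convergence of a carbinol epimer mixture.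

**Step 6**
Reactants: 11 [(2S,3R,4S)-4-[(S)-[4-(benzyloxy)-3-methoxyphenyl](hydroxy)methyl]-2-(4-hydroxy-3-methoxyphenyl)oxolan-3-yl]methanol
Product: 12 4-[(2S,3R,4S)-4-[(S)-hydroxy(4-hydroxy-3-methoxyphenyl)methyl]-3-(hydroxymethyl)oxolan-2-yl]-2-methoxyphenol
Conditions: H2 (1 atm), 10% Pd/C, EtOAc, rt, 1 h
Reagents that add atoms: none
Why: Hydrogenolysis of the aryl benzyl ether over Pd/C in a neutral aprotic solvent is much faster than cleavage of the benzylic carbinol or the cyclic benzylic ether, so all four stereocentres survive.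

**Compound list**
1 | 4-(benzyloxy)-3-methoxybenzaldehyde (O-benzylvanillin) | O=Cc1ccc(OCc2ccccc2)c(OC)c1 | starting material
2 | methyl 4-oxobutanoate | COC(=O)CCC=O | starting material
3 | methyl (3R,4S)-4-[4-(benzyloxy)-3-methoxyphenyl]-3-formyl-4-hydroxybutanoate | COc1cc([C@@H](O)[C@H](C=O)CC(=O)OC)ccc1OCc1ccccc1 | intermediate
4 | (2R)-2-[(S)-[4-(benzyloxy)-3-methoxyphenyl](hydroxy)methyl]-4-methoxy-4-oxobutanoic acid (not isolated) | COc1cc([C@@H](O)[C@H](C(=O)O)CC(=O)OC)ccc1OCc1ccccc1 | intermediate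
5 | (2S,3R)-2-[4-(benzyloxy)-3-methoxyphenyl]-5-oxooxolane-3-carboxylic acid (cis) | O=C1C[C@@H](C(=O)O)[C@@H](c2ccc(OCc3ccccc3)c(OC)c2)O1 | intermediate
6 | 4-formyl-2-methoxyphenyl acetate (vanillin acetate) | CC(=O)Oc1ccc(C=O)cc1OC | starting material
7 | dilithium (2S,3R)-2-[4-(benzyloxy)-3-methoxyphenyl]-5-oxido-2,3-dihydrofuran-3-carboxylate (not isolated) | [Li+].[Li+].[O-]C1=C[C@@H](C([O-])=O)[C@@H](c2ccc(OCc3ccccc3)c(OC)c2)O1 | intermediate
8 | (2S,3R,4S)-4-[(4-acetoxy-3-methoxyphenyl)(hydroxy)methyl]-2-[4-(benzyloxy)-3-methoxyphenyl]-5-oxooxolane-3-carboxylic acid, both carbinol epimers | O=C1[C@H](C(O)c2ccc(OC(C)=O)c(OC)c2)[C@@H](C(=O)O)[C@@H](c2ccc(OCc3ccccc3)c(OC)c2)O1 | intermediate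
9 | (1S,2S,3R,4RS)-1-[4-(benzyloxy)-3-methoxyphenyl]-4-(4-hydroxy-3-methoxyphenyl)-2,3-bis(hydroxymethyl)butane-1,4-diol | COc1cc(C(O)[C@@H](CO)[C@@H](CO)[C@H](O)c2ccc(OCc3ccccc3)c(OC)c2)ccc1O | intermediate
10 | 4-[(2R,3S,4S)-4-[4-(benzyloxy)-3-methoxyphenyl]-4-hydroxy-2,3-bis(hydroxymethyl)butylidene]-2-methoxycyclohexa-2,5-dien-1-one (p-quinone methide, not isolated) | COC1=CC(=C[C@@H](CO)[C@@H](CO)[C@H](O)c2ccc(OCc3ccccc3)c(OC)c2)C=CC1=O | intermediate
11 | [(2S,3R,4S)-4-[(S)-[4-(benzyloxy)-3-methoxyphenyl](hydroxy)methyl]-2-(4-hydroxy-3-methoxyphenyl)oxolan-3-yl]methanol | COc1cc([C@@H](O)[C@@H]2CO[C@H](c3ccc(O)c(OC)c3)[C@H]2CO)ccc1OCc1ccccc1 | intermediate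
12 | 4-[(2S,3R,4S)-4-[(S)-hydroxy(4-hydroxy-3-methoxyphenyl)methyl]-3-(hydroxymethyl)oxolan-2-yl]-2-methoxyphenol | COc1cc([C@@H](O)[C@@H]2CO[C@H](c3ccc(O)c(OC)c3)[C@H]2CO)ccc1O | target

**Step count**
Total steps: 6. Longest linear sequence: 6 (from 1 and 2 to 12).

**Three steps most likely to fail**

Step 5 (the proposed new cyclisation). It could fail through ionisation at C7', capture by the C7' hydroxyl, or slow quinone methide formation. The fallback sets out from 5 and comes back at 11, and reaches the same quinone methide by oxidation instead of dehydration, which is established lignan chemistry. Dianion 7 (from 5, LiN(SiMe3)2) is alkylated trans to the carboxylate with the known bromide [4-(bromomethyl)-2-methoxyphenoxy](tert-butyl)dimethylsilane F5 to give (2S,3R,4R)-2-[4-(benzyloxy)-3-methoxyphenyl]-4-({4-[(tert-butyldimethylsilyl)oxy]-3-methoxyphenyl}methyl)-5-oxooxolane-3-carboxylic acid F6. LiAlH4 reduction gives the silyl-protected triol (1S,2S,3R)-1-[4-(benzyloxy)-3-methoxyphenyl]-4-{4-[(tert-butyldimethylsilyl)oxy]-3-methoxyphenyl}-2,3-bis(hydroxymethyl)butan-1-ol F7, and Bu4NF frees the phenol triol (1S,2S,3R)-1-[4-(benzyloxy)-3-methoxyphenyl]-4-(4-hydroxy-3-methoxyphenyl)-2,3-bis(hydroxymethyl)butan-1-ol F8. 2,3-Dichloro-5,6-dicyano-1,4-benzoquinone (1.0 equiv, CH2Cl2/dioxane, 0 °C) dehydrogenates the p-alkylphenol to quinone methide 10, which closes onto the C9' hydroxyl to give 11; step 6 then follows.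

Step 3 (the aryl acetate of 6 may be attacked or deprotonated by the lithium dianion, or the aldolate may revert). The fallback sets out from 5 and comes back at 8, replacing the lithium aldol by a Lewis-acid Mukaiyama aldol that never exposes the acetate to a basic enolate. Treating 5 with LiN(SiMe3)2 (2.3 equiv) and Me3SiCl in THF at −78 °C gives the bis-silyl ketene acetal trimethylsilyl (2S,3R)-2-[4-(benzyloxy)-3-methoxyphenyl]-5-[(trimethylsilyl)oxy]-2,3-dihydrofuran-3-carboxylate F4. This adds to 6 under BF3·OEt2 in CH2Cl2 at −78 °C, again anti to the ring substituents, and aqueous work-up hydrolyses the silyl ester and silyl ether to give 8.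

Step 1 (the electron-rich aldehyde may react slowly or with eroded anti selectivity). The fallback sets out from 1 and comes back at 5, making the C7'–C8' bond under auxiliary control. (S)-4-Benzyloxazolidin-2-one is acylated (n-BuLi, methyl 4-chloro-4-oxobutanoate) to methyl 4-[(4S)-4-benzyl-2-oxo-1,3-oxazolidin-3-yl]-4-oxobutanoate F1. This is combined with 1 under the direct anti-aldol conditions (MgCl2 10 mol%, Et3N, Me3SiCl, EtOAc, 23 °C), where the chelated Z-enolate is attacked anti to the benzyl group. The product is methyl (3R,4S)-3-[(4S)-4-benzyl-2-oxo-1,3-oxazolidine-3-carbonyl]-4-[4-(benzyloxy)-3-methoxyphenyl]-4-[(trimethylsilyl)oxy]butanoate F2. CF3CO2H in MeOH removes the silyl group and closes the lactone to (4S)-4-benzyl-3-[(2S,3R)-2-[4-(benzyloxy)-3-methoxyphenyl]-5-oxooxolane-3-carbonyl]-1,3-oxazolidin-2-one F3. LiOH/H2O2 (THF/H2O, 0 °C, then acidification) cleaves the auxiliary to give 5.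

**Further compounds**
F1 | step 1 | methyl 4-[(4S)-4-benzyl-2-oxo-1,3-oxazolidin-3-yl]-4-oxobutanoate | COC(=O)CCC(=O)N1[C@@H](Cc2ccccc2)COC1=O
F2 | step 1 | methyl (3R,4S)-3-[(4S)-4-benzyl-2-oxo-1,3-oxazolidine-3-carbonyl]-4-[4-(benzyloxy)-3-methoxyphenyl]-4-[(trimethylsilyl)oxy]butanoate | COc1cc([C@@H](O[Si](C)(C)C)[C@H](C(=O)N2[C@@H](Cc3ccccc3)COC2=O)CC(=O)OC)ccc1OCc1ccccc1
F3 | step 1 | (4S)-4-benzyl-3-[(2S,3R)-2-[4-(benzyloxy)-3-methoxyphenyl]-5-oxooxolane-3-carbonyl]-1,3-oxazolidin-2-one | O=C1C[C@@H](C(=O)N2[C@@H](Cc3ccccc3)COC2=O)[C@@H](c2ccc(OCc3ccccc3)c(OC)c2)O1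
F4 | step 3 | trimethylsilyl (2S,3R)-2-[4-(benzyloxy)-3-methoxyphenyl]-5-[(trimethylsilyl)oxy]-2,3-dihydrofuran-3-carboxylate | C[Si](C)(C)OC1=C[C@@H](C(=O)O[Si](C)(C)C)[C@@H](c2ccc(OCc3ccccc3)c(OC)c2)O1
F5 | step 5 | [4-(bromomethyl)-2-methoxyphenoxy](tert-butyl)dimethylsilane | COc1cc(CBr)ccc1O[Si](C)(C)C(C)(C)C
F6 | step 5 | (2S,3R,4R)-2-[4-(benzyloxy)-3-methoxyphenyl]-4-({4-[(tert-butyldimethylsilyl)oxy]-3-methoxyphenyl}methyl)-5-oxooxolane-3-carboxylic acid | O=C1[C@H](Cc2ccc(O[Si](C)(C)C(C)(C)C)c(OC)c2)[C@@H](C(=O)O)[C@@H](c2ccc(OCc3ccccc3)c(OC)c2)O1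
F7 | step 5 | (1S,2S,3R)-1-[4-(benzyloxy)-3-methoxyphenyl]-4-{4-[(tert-butyldimethylsilyl)oxy]-3-methoxyphenyl}-2,3-bis(hydroxymethyl)butan-1-ol | COc1cc(C[C@@H](CO)[C@@H](CO)[C@H](O)c2ccc(OCc3ccccc3)c(OC)c2)ccc1O[Si](C)(C)C(C)(C)C
F8 | step 5 | (1S,2S,3R)-1-[4-(benzyloxy)-3-methoxyphenyl]-4-(4-hydroxy-3-methoxyphenyl)-2,3-bis(hydroxymethyl)butan-1-ol | COc1cc(C[C@@H](CO)[C@@H](CO)[C@H](O)c2ccc(OCc3ccccc3)c(OC)c2)ccc1O
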